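In 4.00 min the ash run had reached 14.6% product, and in 50.0 s the birch run had reached 5.0%. I had to decide whether the next flask should keep 44 µM of free catalyst or go back to 22 µM.

the same everywhere: substrate 22 mM
- birch: reagent 33 mM; free catalyst 44 µM; the very flask that is asked about, followed so far
- ash: reagent 33 mM; free catalyst 22 µM; run made earlier
- flask: reagent 33.0 mM; free catalyst 44 µM

birch run (percent of the substrate charged)

| time / s | product / % | substrate / % |
|---|---|---|
| 10.0 | 0 | 98.5 |
| 15.0 | 0.8 | 96.3 |
| 20.0 | 1.3 | 97.1 |
| 30.0 | 1.9 | 97.9 |
| 40.0 | 4.8 | 94.9 |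
| 50.0 | 5.0 | 93.4 |

ash run (percent of the substrate charged)

| time / min | product / % | substrate / % |
|---|---|---|
| 0.500 | 2.0 | 97.5 |
| 1.00 | 3.9 | 97.1 |
| 1.50 | 3.2 | 95.4 |
| 2.50 | 9.2 | 90.0 |
| 3.00 | 9.6 | 89.1 |
| 4.00 | 14.6 | 87.5 |

(scatter of a reading: 1 percentage point)

1. apparent order in free catalyst when 10% of the substrate are converted (percent change of the rate of making product for one percent more free catalyst charged)



So I counted turnovers, using the last reading of each run:

birch: 5.0% × 22 mM / (44 µM × 50.0 s) = 30.0 min⁻¹

ash: 14.6% × 22 mM / (22 µM × 4.00 min) = 36.5 min⁻¹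

That is T, the turnovers per minute for each catalyst charged. As read, T in birch came out lower than in ash, which gives the order n:

n = 1 + ln(T birch / T ash) / ln(44 µM / 22 µM) = 0.717

A scatter of 1 percentage point on a reading of 5.0% left n rough. Still, the readings put the birch rate at 1.64 times the ash rate, so I kept 44 µM. At that T, the 50.0 turnovers to 10% conversion should take 1.67 min.

The forecast gave 0.8, above my n, and added: "Simple first order remains possible".

The flask gave 0.86.

    reagent + free catalyst ⇌ catalyst intermediate A (K = 44.0 M⁻¹, k = 8500 M⁻¹ min⁻¹)
    substrate + catalyst intermediate A → catalyst intermediate B (k = 14000 M⁻¹ min⁻¹)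
    catalyst intermediate B ⇌ catalyst intermediate C (K = 1.80, k = 1100 min⁻¹)
    catalyst intermediate C → free catalyst + product (k = 110 min⁻¹)
    2 free catalyst ⇌ resting dimer, settled at all times (K = 40000 M⁻¹)

The flask reached 10% at 1.45 min, sooner than my 1.67 min, at 1.46 mM min⁻¹, so T was 33.2 min⁻¹. Carried to the ash run with that order, T comes to about 36.6 min⁻¹, beside the 36.5 min⁻¹ read there from one scattered reading. At 1.00 min substrate was passing to product with 93.0% of its charge present, and the flask held 30.8% of its catalyst as catalyst intermediate C, the largest share then. At 100 min the flask's substrate stood at 0%, its reagent at 33.3% of its own charge, and resting dimer held 46.2% of the catalyst charged.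

All runs come from a simulation from invented constants; the scatter is artificial.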